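**Retrosynthetic overview**
1. Target 11 ⇐ spiro ketone 10 by carbonyl methylenation (C7=CH2 made last).
2. 10 ⇐ acyclic bromochloro keto-alkene 8: ring A is closed by forming the C6–C11 spiro bond together with C10–Br, when an anodically generated bromonium ion is captured by the enolized ketone.
3. 8 ⇐ methyl ketone 5 + prenyl bromide 6 (C8–C9 bond by kinetic enolate alkylation).
4. 5 ⇐ (S)-limonene 1: the C6–H centre of 1 directs trans-diaxial chlorohydrin formation (C2–Cl, C3–O); ozonolysis and OH→Br with retention follow.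
5. Ring order: ring B is bought in 1; ring A is formed last, in the electrochemical step.

Assumption: positions are given in chamigrene numbering (ring B = C1–C6 with spiro C6, Cl on C2, Br and CH3 on C3; ring A = C6–C11 with Br on C10 and C11 the CMe2 carbon; C14 = exocyclic CH2), and 1 is used at ≥98% ee.

Step 1
Reactants: 1 (S)-(−)-limonene
Product: 2 (1R,2R,4S)-2-chloro-1-methyl-4-(prop-1-en-2-yl)cyclohexan-1-ol
Conditions: NCS (1.1 equiv), acetone/H2O 4:1, 0 °C → rt
Reagents that add atoms: N-chlorosuccinimide, O=C1CCC(=O)N1Cl; water, O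
Why: Electrophilic chlorohydrin formation occurs at the more electron-rich trisubstituted ring alkene with Markovnikov, trans-diaxial (Fürst–Plattner) anti addition, Cl entering C2 on the face away from the equatorial isopropenyl group and water entering C3 on the other face, so the C6 centre bought in 1 sets both new centres, as in the known NBS/water bromohydrin of limonene.

Step 2
Reactants: 2 (1R,2R,4S)-2-chloro-1-methyl-4-(prop-1-en-2-yl)cyclohexan-1-ol
Product: 4 1-[(1S,3R,4R)-3-chloro-4-hydroxy-4-methylcyclohexyl]ethan-1-one, via secondary ozonide 3 (not isolated)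
Conditions: O3, CH2Cl2, −78 °C; then Me2S, −78 °C → rt
Reagents that add atoms: ozone, [O-][O+]=O
Why: Ozonolysis with reductive work-up cleaves the only remaining alkene to the methyl ketone and touches no stereocentre.

Step 3
Reactants: 4 1-[(1S,3R,4R)-3-chloro-4-hydroxy-4-methylcyclohexyl]ethan-1-one
Product: 5 1-[(1S,3R,4R)-4-bromo-3-chloro-4-methylcyclohexyl]ethan-1-one
Conditions: Me3SiBr (2 equiv), CH2Cl2, −20 → 0 °C
Reagents that add atoms: bromotrimethylsilane, C[Si](C)(C)Br
Why: SN1 substitution of the tertiary alcohol with neighbouring-group participation of the anti-periplanar axial C2–Cl lets bromide enter C3 on the face the oxygen leaves (retention), giving the trans-diaxial bromochloride with C3 fixed relative to C2 and with no halogen migration, because a bridging Cl is opened at the tertiary carbon.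

Step 4
Reactants: 5 1-[(1S,3R,4R)-4-bromo-3-chloro-4-methylcyclohexyl]ethan-1-one; 6 1-bromo-3-methylbut-2-ene (prenyl bromide)
Product: 8 1-[(1S,3R,4R)-4-bromo-3-chloro-4-methylcyclohexyl]-5-methylhex-4-en-1-one, via lithium enolate 7 (not isolated)
Conditions: LiN(SiMe3)2 (1.05 equiv), THF, −78 °C; then 6 (1.5 equiv), DMPU, −78 → −40 °C
Reagents that add atoms: none
Why: Kinetic enolate alkylation: the hindered amide removes a methyl proton at −78 °C and the less substituted enolate is alkylated by the allylic bromide (SN2) faster than it equilibrates or than E2 occurs at the tertiary bromide, and no stereocentre is touched.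

Step 5
Reactants: 8 1-[(1S,3R,4R)-4-bromo-3-chloro-4-methylcyclohexyl]-5-methylhex-4-en-1-one
Product: 10 (4S,6S,8R,9R)-4,9-dibromo-8-chloro-5,5,9-trimethylspiro[5.5]undecan-1-one, via bromonium ion 9 (not isolated)
Conditions: LiBr (1.5 equiv), nBu4NPF6 (0.1 M), HFIP/CH2Cl2 4:1, undivided cell, graphite anode, Pt cathode, 5 mA cm−2, 2.2 F mol−1, −10 °C → rt
Reagents that add atoms: lithium bromide, [Li+].[Br-]
Why: Proposed new method: anodic oxidation of bromide in HFIP gives an electrophilic bromine carrier that forms the bromonium ion at the only electron-rich alkene, and its tertiary carbon C11 is captured (Markovnikov, anti to Br) by C6 of the ketone in its enol form through a chair-like six-membered transition state, the closest known chemistry being anodic bromide-mediated halocyclizations and bromonium-induced cation–olefin (polyene) cyclizations ended by enol derivatives; C10 is set by the anti addition with Br equatorial, the spiro centre C6 is set by C–C bond formation on the equatorial face of the ring-flipped ring B conformer (Br and Cl equatorial), which places C11 cis to Cl and avoids a syn-axial C7/Cl contact, and the epimers at C6 and C10 that also form are removed by chromatography.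

Step 6
Reactants: 10 (4S,6S,8R,9R)-4,9-dibromo-8-chloro-5,5,9-trimethylspiro[5.5]undecan-1-one
Product: 11 (2S,6R,8R,9R)-2,9-dibromo-8-chloro-1,1,9-trimethyl-5-methylidenespiro[5.5]undecane
Conditions: Cp2TiMe2 (3 equiv), toluene/THF, 65 °C, dark
Reagents that add atoms: dimethyltitanocene Cp2TiMe2, C[Ti](C)(C1C=CC=C1)C1C=CC=C1
Why: Carbonyl methylenation with Cp2TiMe2 (Petasis olefination) is non-basic and works on hindered α-quaternary ketones, so the alkyl halides survive and no stereocentre is touched.

**Compound list**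
1 | (S)-(−)-limonene, (4S)-1-methyl-4-(prop-1-en-2-yl)cyclohex-1-ene | CC1=CC[C@H](CC1)C(C)=C | starting material
2 | (1R,2R,4S)-2-chloro-1-methyl-4-(prop-1-en-2-yl)cyclohexan-1-ol | CC(=C)[C@H]1CC[C@@](C)(O)[C@H](Cl)C1 | intermediate
3 | secondary ozonide, (1R,2R,4S)-2-chloro-1-methyl-4-(3-methyl-1,2,4-trioxolan-3-yl)cyclohexan-1-ol (both configurations at the trioxolane carbon) | CC2(OCOO2)[C@H]1CC[C@@](C)(O)[C@H](Cl)C1 | intermediate
4 | 1-[(1S,3R,4R)-3-chloro-4-hydroxy-4-methylcyclohexyl]ethan-1-one | CC(=O)[C@H]1CC[C@@](C)(O)[C@H](Cl)C1 | intermediate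
5 | 1-[(1S,3R,4R)-4-bromo-3-chloro-4-methylcyclohexyl]ethan-1-one | CC(=O)[C@H]1CC[C@@](C)(Br)[C@H](Cl)C1 | intermediate
6 | 1-bromo-3-methylbut-2-ene (prenyl bromide) | CC(C)=CCBr | starting material
7 | lithium enolate, lithium 1-[(1S,3R,4R)-4-bromo-3-chloro-4-methylcyclohexyl]ethen-1-olate | C=C([O-])[C@H]1CC[C@@](C)(Br)[C@H](Cl)C1.[Li+] | intermediate
8 | 1-[(1S,3R,4R)-4-bromo-3-chloro-4-methylcyclohexyl]-5-methylhex-4-en-1-one | CC(C)=CCCC(=O)[C@H]1CC[C@@](C)(Br)[C@H](Cl)C1 | intermediate
9 | bromonium ion, (3S)-3-{3-[(1S,3R,4R)-4-bromo-3-chloro-4-methylcyclohexyl]-3-oxopropyl}-2,2-dimethylbromiran-1-ium | CC1(C)[Br+][C@H]1CCC(=O)[C@H]2CC[C@@](C)(Br)[C@H](Cl)C2 | intermediate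
10 | (4S,6S,8R,9R)-4,9-dibromo-8-chloro-5,5,9-trimethylspiro[5.5]undecan-1-one | O=C1CC[C@H](Br)C(C)(C)[C@@]12CC[C@@](C)(Br)[C@H](Cl)C2 | intermediate
11 | (2S,6R,8R,9R)-2,9-dibromo-8-chloro-1,1,9-trimethyl-5-methylidenespiro[5.5]undecane | C=C1CC[C@H](Br)C(C)(C)[C@@]12CC[C@@](C)(Br)[C@H](Cl)C2 | target

**Step count**
Total steps: 6. Longest linear sequence: 6 steps (1 → 11).

**Steps most likely to fail**

(a) The electrochemical closure of 8 to 10 (step 5, the proposed new method) is the least certain step.
- The carbonyl oxygen may capture the bromonium ion first, and dibromide formation or α-bromination may compete.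
- The face selectivity at C6 rests on a conformational argument only.
- The two chair arrangements that lead to the C10 epimers differ only in remote contacts, so selectivity at C10 is expected to be low. The (4R) epimer of 10 will be the main by-product and has to be separated (silica, then HPLC).

The fallback uses known chemistry, sets out from 8 and comes back at 10. Isopropenyl acetate and TsOH convert 8 into the enol acetate 1-[(3R,4R)-4-bromo-3-chloro-4-methylcyclohexylidene]-5-methylhex-4-en-1-yl acetate F6 (mixture of alkene isomers). This is a preformed carbon nucleophile that cannot be captured at oxygen. F6 is then cyclized with the bromonium donor Et2SBr·SbCl5Br in MeNO2 at −25 °C, a bromonium-induced cation–olefin cyclization ended by an enol ester. The acetyl group is lost on work-up and 10 is obtained.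

(b) The alkylation of 5 (step 4) puts a strong base next to a tertiary bromide and a γ-chloro ketone, so E2 and cyclopropane formation threaten.

The fallback sets out from 4 and comes back at 8, so the base-sensitive bromide is installed after the C–C bond. K2CO3 in MeOH closes the trans-chlorohydrin of 4 to the epoxy ketone 1-[(1S,3S,6R)-6-methyl-7-oxabicyclo[4.1.0]heptan-3-yl]ethan-1-one F3. LiN(iPr)2 at −78 °C and then 6 give 5-methyl-1-[(1S,3S,6R)-6-methyl-7-oxabicyclo[4.1.0]heptan-3-yl]hex-4-en-1-one F4. LiCl/AcOH in THF opens the epoxide trans-diaxially at C2 to 1-[(1S,3R,4R)-3-chloro-4-hydroxy-4-methylcyclohexyl]-5-methylhex-4-en-1-one F5. PBr3 in Et2O at −20 °C converts the tertiary alcohol into the bromide with retention, as in step 3, to give 8.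

(c) The chlorohydrin formation (step 1) may give allylic chlorination of the isopropenyl group or a lower diastereomer ratio than the bromine analogue.

The fallback sets out from 1 and comes back at 2 through the literature bromohydrin route. NBS in aqueous acetone gives (1R,2R,4S)-2-bromo-1-methyl-4-(prop-1-en-2-yl)cyclohexan-1-ol F1. NaOH closes it to the trans-epoxide (1R,4S,6S)-1-methyl-4-(prop-1-en-2-yl)-7-oxabicyclo[4.1.0]heptane F2. LiCl/AcOH opens F2 trans-diaxially at the secondary carbon to give 2.

**Further compounds**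
F1 | step 1 | (1R,2R,4S)-2-bromo-1-methyl-4-(prop-1-en-2-yl)cyclohexan-1-ol | CC(=C)[C@H]1CC[C@@](C)(O)[C@H](Br)C1
F2 | step 1 | (1R,4S,6S)-1-methyl-4-(prop-1-en-2-yl)-7-oxabicyclo[4.1.0]heptane | CC(=C)[C@H]1CC[C@@]2(C)O[C@H]2C1
F3 | step 4 | 1-[(1S,3S,6R)-6-methyl-7-oxabicyclo[4.1.0]heptan-3-yl]ethan-1-one | CC(=O)[C@H]1CC[C@@]2(C)O[C@H]2C1
F4 | step 4 | 5-methyl-1-[(1S,3S,6R)-6-methyl-7-oxabicyclo[4.1.0]heptan-3-yl]hex-4-en-1-one | CC(C)=CCCC(=O)[C@H]1CC[C@@]2(C)O[C@H]2C1
F5 | step 4 | 1-[(1S,3R,4R)-3-chloro-4-hydroxy-4-methylcyclohexyl]-5-methylhex-4-en-1-one | CC(C)=CCCC(=O)[C@H]1CC[C@@](C)(O)[C@H](Cl)C1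
F6 | step 5 | 1-[(3R,4R)-4-bromo-3-chloro-4-methylcyclohexylidene]-5-methylhex-4-en-1-yl acetate | CC(C)=CCCC(OC(C)=O)=C1CC[C@@](C)(Br)[C@H](Cl)C1
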